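## Structural features

GA55 is a C19 gibberellin: ring A (C1–C5, C10) and cyclopentane ring B (C5, C6, C8, C9, C10) share the C5–C10 bond, ring C (C8, C9, C11–C14) is fused to ring B at C8–C9, and ring D (C8, C14, C13, C16, C15) forms a bicyclo[3.2.1]octane with ring C. A γ-lactone (C19 carbonyl on C4, oxygen on C10) bridges ring A on the face opposite H5. There are nine stereocentres, all contiguous except C13 (C1–C10–C5–C4–C3 around ring A, C5–C6–C8–C9–C10 around ring B); C4, C8, C10 and C13 are fully substituted. The 1β- and 3β-hydroxyls are syn-diaxial on the face away from the lactone, the C7 acid on C6 is trans to the C4 branch on C5, and C13 bears a tertiary allylic alcohol beside the exocyclic C16=C17 alkene. Fragile points: the 3-hydroxyl is β to the lactone carbonyl (retro-aldol and C3 epimerization in base), a 1-hydroxy-3-ketone precursor can eliminate, C6 epimerizes once C7 is a carbonyl, and the 13-hydroxy-16-ene unit rearranges in strong acid. The real difficulty is the crowded ring B (quaternary C8 next to C9 with H9 cis to C15, oxygenated quaternary C10) combined with four correctly oriented oxygenated carbons on ring A and the lactone. The key step exploits that ring C has one oxygen only, at C13, 1,4 to C9 and 1,3 to C8, while C9 is next to carbonyl-level C10. Ring C is therefore the adduct of a 2-silyloxybutadiene and a ring B cyclopentenone whose C8=C9 bond is conjugated to a C10 ketone.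

## Logic of the disconnections

30 ⇐ 28. No skeletal bond is cut: the C7 acid is taken back to a primary alcohol. C7 stays at the alcohol level through all enolate chemistry so that C6 cannot epimerize. The forward step must oxidize one primary alcohol in the presence of two secondary and one tertiary alcohol.

28 ⇐ 27. C13–C16 is cut (ring D). A ketyl–alkyne closure gives the tertiary alcohol and the exocyclic alkene together and reduces the bicyclo[3.2.1] unit to a cyclohexanone carrying a propargyl group on C8. The demand is that C13 be the only reducible carbonyl at that stage.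

27 ⇐ 25 ⇐ 24. Protecting groups are removed in one operation and the C3 carbinol is traced to a ketone. This places a 1,3-oxygen pattern in ring A that an aldol can make. The hydride must enter C3 from the lactone face, which the axial 1β-silyloxy group enforces.

24 ⇐ 22. C1–C2 is cut (ring A) by an intramolecular aldol between a C3 methyl ketone and a C1 aldehyde. Only one enolate and one electrophile are possible, and the cut removes ring A and the C1 stereocentre. The demand is kinetic control giving the axial 1β-oxygen without dehydration.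

22 ⇐ 20 ⇐ 19 ⇐ 18. The C1 aldehyde is a cleaved vinyl group, and C3–C4 is cut (acetyl unit on the lactone α-carbon, introduced as an aldol then oxidized). This makes C4 the last quaternary centre to be set. The electrophile must add to the convex face of the bicyclic lactone enolate.

18 ⇐ 16. C1–C10 and O–C19 are cut: vinyl addition to the C10 ketone and lactonization of the resulting alkoxide. The lactone and the C10 centre come from a simple keto ester. Addition must occur on the face of H5 and H9.

16 ⇐ 15. C4–C5 is cut (enolate alkylation with a propanoate α-electrophile). Enolization must be regioselective for the C5 methylene, and alkylation must be trans to the C7 arm.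

15 ⇐ 14 ⇐ 11 + 13. C8–C14 and C9–C11 are cut (ring C, the key cycloaddition), after the C13 enol ether is retraced from its ketal. The bicycle falls to a monocyclic enone whose single stereocentre (C6) must control C8 and C9. Three design changes serve this step:
- the alkyne carries a silyl cap, so it tolerates the Lewis acid and the later strong bases;
- the C7 oxygen carries a bulky, acid-stable tert-butyldiphenylsilyl group;
- the diene is the tert-butyldimethylsilyl dienol ether, more robust than a trimethylsilyl one.

11 ⇐ 10 ⇐ 8 + 9. C8–C15 is cut (propargyl 1,2-addition), followed by oxidative 1,3-transposition. This fixes the enone regiochemistry without a regiochemical choice. The C6 centre, α to the ketone in 8, must not be enolized.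

8 ⇐ 7 ⇐ 6. C9=C10 is cut (ring-closing metathesis) and C8–C9 (vinyl addition to a Weinreb amide). The ring becomes an acyclic chain with one stereocentre.

6 ⇐ 5 ⇐ 4 ⇐ 3 ⇐ 1 + 2. C6–C7 is cut (auxiliary-controlled hydroxymethylation). Absolute configuration comes from a recoverable oxazolidinone with a predictable facial sense. 13 ⇐ 12 is O-silylation of an enone.

## Other disconnections considered

Alternative 1: The C6–C8 bond is traced to the C7–C8 bond of a six-membered ring B (ring contraction). In the forward sense, irradiation of the 6-diazo-7-ketone A3 in aqueous solvent triggers a Wolff rearrangement: C8 shifts to C6 with retention and the ketene is hydrated to the C7 acid. The product is the 1,3-bis(tert-butyldimethylsilyl) ether A1, one deprotection from the target. A3 would come from steviol A2.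
- In favour: A2 already holds rings C and D, the 13-hydroxy-16-ene unit and the absolute configuration at C4, C5, C8, C9 and C13. The key step also delivers C7 at the acid level.
- Against, here: turning A2 into A3 needs excision of the C10 methyl with lactone formation, oxygenation of unactivated C1 and C3, and a C6/C7 diazoketone on an unactivated ring B. These are remote oxidations with little intrinsic selectivity. C6 would be set by protonation of the ketene hydrate, and the carbene could engage the 16-ene.
- Comparison: on structure A2 is better, since it supplies more of the skeleton and stereocentres ready-made. On mechanism the 1,2-shift is as stereospecific as the suprafacial cycloaddition, but C6 rests on a protonation and not on a centre carried from the start. On step economy the key step lies closer to the target (better), yet the C–H oxidations before A3 are hard to bound, whereas the chosen plan derives every oxygen from a carbonyl group.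

Alternative 2: C8–C9 and C12–C13 are cut. In the forward sense, Rh2(S-DOSP)4 decomposes the vinyl diazoketone A5; the carbenoid at C9 cyclopropanates the C8=C15 bond of the tethered 1,2-bis(silyloxy)cyclopentadiene (ring B). The cis-divinylcyclopropane then undergoes Cope rearrangement (C12–C13, ring C) to the tricycle A4.
- In favour: rings B, C and D and both quaternary centres C8 and C13, with the C13 oxygen in place, arise in one catalyst-controlled operation from an achiral precursor. Tandem cyclopropanation/Cope is an established formal [4+3] reaction type.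
- Against, here: the dioxygenated cyclopentadiene of A5 can scramble by 1,5-hydrogen shifts and dimerize. Enantioinduction by this catalyst is least reliable for acceptor-only diazoketones. A4 also still needs:
  - reduction of the 9(11)-alkene from the correct face (H9);
  - differentiation of the C6 gem-diester to a single C7 carboxyl of defined configuration;
  - methylenation of C16;
  - all of ring A and the lactone.
- Comparison: on structure it is better than the chosen plan for rings C and D, with no separate ring D closure and C13 set together with C8. On mechanism the relative configuration is fixed by a concerted boat Cope, equal in rigour to the Diels–Alder step, but the absolute configuration depends on catalyst control that is less predictable than an auxiliary. On step economy the B/C/D core is shorter, but the repairs at C6, C9 and C16 consume much of the gain, and ring A would be built as in the chosen plan.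

Alternative 3: C4–C5 and C10–O are cut. In the forward sense, MeAlCl2 opens the (3S,4S)-epoxide of the epoxy alcohol A7 at C4, the C5=C10 alkene attacks C4 (ring A), and the C19 hydroxyl traps the C10 cation (oxolane) to give the hydroxy ether A6.
- In favour: C3, C4, C5 and C10 are set in one stereospecific step (inversion at C4, chair transition state). Rings C and D are already in place.
- Against, here: A6 has no oxygen at C1 and offers no handle to introduce the 1β-hydroxyl, which is decisive for this target. The 19,10-ether must still be oxidized to the lactone, the hindered C7 nitrile hydrolysed under conditions that endanger the 3-hydroxy lactone, and C16 methylenated. Facial selectivity of the alkene and competing elimination or hydride shifts are further concerns.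
- Comparison: on structure it is better than the chosen plan for ring A of a 1-deoxy gibberellin, with four centres in one step against four steps. On mechanism the cationic cascade is more stereospecific than a series of separate carbonyl additions, but less tolerant of neighbouring functionality. On step economy it is shorter to ring A, but it loses here because C1 oxygenation and C19 oxidation have no good solution.

Key step: step 10

Remark: gibberellane numbering is used for all intermediates. β is the face of ring B carrying H5, H9, C7 and C15; α is the face carrying C11, C14, the C10–O bond and C4. 3-Bromo-1-(trimethylsilyl)prop-1-yne and ethyl (S)-2-(trifluoromethylsulfonyloxy)propanoate are taken as purchasable.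

## Route

Step 1
Reactants: 1 (S)-4-benzyloxazolidin-2-one; 2 pent-4-enoyl chloride
Product: 3 (S)-4-benzyl-3-(pent-4-enoyl)oxazolidin-2-one
Conditions: n-BuLi, THF, −78 °C; then 2, −78 → 0 °C
Reagents that add atoms: none
Why: N-acylation of the lithiated oxazolidinone by an acid chloride; no stereocentre is formed and the auxiliary centre is untouched.

Step 2
Reactants: 3 (S)-4-benzyl-3-(pent-4-enoyl)oxazolidin-2-one
Product: 4 (S)-4-benzyl-3-[(R)-2-(hydroxymethyl)pent-4-enoyl]oxazolidin-2-one
Conditions: TiCl4, iPr2NEt, CH2Cl2, 0 °C; then 1,3,5-trioxane, TiCl4, 0 °C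
Reagents that add atoms: 1,3,5-trioxane, C1OCOCO1
Why: Evans auxiliary hydroxymethylation (aldol-type addition of the chelated Z titanium enolate to formaldehyde released from trioxane); the electrophile adds to the enolate face opposite the benzyl group, which sets C6 as (R) here, the arrangement that becomes (S) in enone 11.

Step 3
Reactants: 4 (S)-4-benzyl-3-[(R)-2-(hydroxymethyl)pent-4-enoyl]oxazolidin-2-one
Product: 5 (R)-2-(hydroxymethyl)-N-methoxy-N-methylpent-4-enamide
Conditions: MeNH(OMe)·HCl, AlMe3, CH2Cl2, −10 → 0 °C
Reagents that add atoms: N,O-dimethylhydroxylamine hydrochloride, CNOC.Cl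
Why: Aluminium amide transamidation to the Weinreb amide, directed to the exocyclic carbonyl by the β-hydroxyl (as its aluminium alkoxide); C6 is not enolized and the auxiliary is recovered.

Step 4
Reactants: 5 (R)-2-(hydroxymethyl)-N-methoxy-N-methylpent-4-enamide
Product: 6 (R)-2-[(tert-butyldiphenylsilyloxy)methyl]-N-methoxy-N-methylpent-4-enamide
Conditions: t-BuPh2SiCl, imidazole, DMF, rt
Reagents that add atoms: tert-butyl(chloro)diphenylsilane, CC(C)(C)[Si](Cl)(c1ccccc1)c1ccccc1
Why: Silylation of the primary alcohol; the bulky, acid-stable silyl ether later shields one face of the enone and survives the Lewis acid and ketalization steps.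

Step 5
Reactants: 6 (R)-2-[(tert-butyldiphenylsilyloxy)methyl]-N-methoxy-N-methylpent-4-enamide
Product: 7 (R)-4-[(tert-butyldiphenylsilyloxy)methyl]hepta-1,6-dien-3-one
Conditions: CH2=CHMgBr, THF, −78 → 0 °C; quench into cold 1 M HCl
Reagents that add atoms: vinylmagnesium bromide, C=C[Mg]Br
Why: Weinreb ketone synthesis; the chelated tetrahedral intermediate prevents over-addition and protects C6 from enolization, and the acidic quench removes the liberated amine before it can add to the enone.

Step 6
Reactants: 7 (R)-4-[(tert-butyldiphenylsilyloxy)methyl]hepta-1,6-dien-3-one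
Product: 8 (R)-5-[(tert-butyldiphenylsilyloxy)methyl]cyclopent-2-en-1-one
Conditions: (H2IMes)(PCy3)Cl2Ru=CHPh (second-generation Grubbs catalyst, 3 mol%), CH2Cl2, 40 °C
Reagents that add atoms: none
Why: Ring-closing metathesis of a vinyl ketone and a terminal alkene to a cyclopentenone under neutral conditions, so the α-centre C6 is preserved.

Step 7
Reactants: 8 (R)-5-[(tert-butyldiphenylsilyloxy)methyl]cyclopent-2-en-1-one; 9 3-bromo-1-(trimethylsilyl)prop-1-yne
Product: 10 (5R)-5-[(tert-butyldiphenylsilyloxy)methyl]-1-[3-(trimethylsilyl)prop-2-yn-1-yl]cyclopent-2-en-1-ol (C1 epimers)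
Conditions: Zn, THF, 0 °C → rt; NH4Cl (aq)
Reagents that add atoms: none
Why: Barbier propargylation: the organozinc adds 1,2 to the enone carbonyl through its allenyl form (SE2′), giving the homopropargylic tertiary alcohol without basic conditions; the new carbinol centre is destroyed in step 8.

Step 8
Reactants: 10 (5R)-5-[(tert-butyldiphenylsilyloxy)methyl]-1-[3-(trimethylsilyl)prop-2-yn-1-yl]cyclopent-2-en-1-ol
Product: 11 (S)-4-[(tert-butyldiphenylsilyloxy)methyl]-3-[3-(trimethylsilyl)prop-2-yn-1-yl]cyclopent-2-en-1-one
Conditions: pyridinium chlorochromate (C5H5NH)[CrO3Cl], 4 Å MS, CH2Cl2, rt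
Reagents that add atoms: pyridinium chlorochromate, [O-][Cr](=O)(=O)Cl.c1cc[nH+]cc1
Why: Babler–Dauben oxidative transposition: [3,3] shift of the tertiary allylic chromate ester and oxidation give the 3-substituted enone with unambiguous regiochemistry; C6 is now γ to the carbonyl and is not touched.

Step 9
Reactants: 12 but-3-en-2-one
Product: 13 2-(tert-butyldimethylsilyloxy)buta-1,3-diene
Conditions: t-BuMe2SiOTf, Et3N, Et2O, 0 °C
Reagents that add atoms: tert-butyldimethylsilyl trifluoromethanesulfonate, CC(C)(C)[Si](C)(C)OS(=O)(=O)C(F)(F)F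
Why: Soft enolization and O-silylation of the methyl ketone to the cross-conjugated silyl dienol ether.

Step 10
Reactants: 11 (S)-4-[(tert-butyldiphenylsilyloxy)methyl]-3-[3-(trimethylsilyl)prop-2-yn-1-yl]cyclopent-2-en-1-one; 13 2-(tert-butyldimethylsilyloxy)buta-1,3-diene
Product: 14 cis-hydrindanone silyl enol ether (10-ketone; 12-ene 13-OSiMe2t-Bu; 8β-[3-(trimethylsilyl)prop-2-ynyl]; 6β-CH2OSiPh2t-Bu; 9β-H)
Conditions: AlBr3/AlMe3 (10:1, 0.3 equiv), 13 (3 equiv), toluene/CH2Cl2, −20 → 0 °C; Et3N then NaHCO3 (aq)
Reagents that add atoms: none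
Why: Lewis acid-promoted Diels–Alder reaction of a β-substituted cycloalkenone with a 2-silyloxybutadiene, a known reaction type. The aluminium Lewis acid binds the C10 carbonyl and lowers the LUMO of the C8=C9 bond; the diene adds in a concerted, asynchronous [4+2] process in which C8–C14 bonding is ahead. Ring C is closed by this intermolecular cycloaddition, both new bonds (C8–C14 and C9–C11) forming suprafacially on the dienophile. The nucleophilic diene terminus next to the silyloxy carbon bonds to the electrophilic β-carbon C8, so the oxygen ends at C13, 1,4 to C9. C9 is fixed by the suprafacial addition, which makes the B/C fusion cis (H9 cis to C15). C8 is fixed by the C6 centre: the bulky silyloxymethyl group on the adjacent carbon shields its own face, so the diene approaches anti to it and ring C ends on the α-face. The step needs reactivity from a β,β-disubstituted enone and survival of the diene; the mixed aluminium promoter, the robust tert-butyldimethylsilyl dienol ether and the silyl cap on the alkyne are chosen for that.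

Step 11
Reactants: 14 cis-hydrindanone silyl enol ether
Product: 15 13,13-ethylenedioxy 10-ketone
Conditions: HOCH2CH2OH (5 equiv), camphorsulfonic acid (5 mol%), CH2Cl2, 0 °C → rt
Reagents that add atoms: ethane-1,2-diol, OCCO
Why: Acid-catalysed acetalization of the silyl enol ether (protonation at C12, capture of the C13 silyloxycarbenium ion by the diol, loss of silanol); no water is formed, and the hindered C10 cyclopentanone and the tert-butyldiphenylsilyl ether are left alone.

Step 12
Reactants: 15 13,13-ethylenedioxy 10-ketone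
Product: 16 5α-(1-ethoxy-1-oxopropan-2-yl) 10-ketone (5β-H; C4 configuration immaterial)
Conditions: LiN(SiMe3)2, THF, −78 °C; ethyl (S)-2-(trifluoromethylsulfonyloxy)propanoate, −78 → −30 °C
Reagents that add atoms: ethyl (S)-2-(trifluoromethylsulfonyloxy)propanoate, CCOC(=O)[C@H](C)OS(=O)(=O)C(F)(F)F
Why: SN2 alkylation of the kinetic lithium enolate (the C5 methylene is deprotonated in preference to the hindered ring-fusion C9–H) by an α-triflyloxy ester; the electrophile enters anti to the adjacent C7 arm and the C8 propargyl group, giving the trans C5/C6 relationship, and the C4 centre is erased in step 14.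

Step 13
Reactants: 16 5α-(1-ethoxy-1-oxopropan-2-yl) 10-ketone
Product: 18 10β-vinyl 19,10-γ-lactone (C4 epimers), via hydroxy ester 17 (not isolated)
Conditions: CeCl3, CH2=CHMgBr, THF, −78 → 0 °C; then rt
Reagents that add atoms: vinylmagnesium bromide, C=C[Mg]Br
Why: Organocerium 1,2-addition (low basicity, no enolization of C5 or C9) to the ketone from the convex β-face, which carries only H5 and H9 next to the carbonyl, anti to the C5 branch and to C11; the 10α-alkoxide is cis to C4 and closes the γ-lactone by intramolecular acylation with loss of ethoxide.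

Step 14
Reactants: 18 10β-vinyl 19,10-γ-lactone
Product: 19 4-(1-hydroxyethyl) lactone (C4 set; carbinol epimers)
Conditions: LiN(iPr)2, THF, −78 °C; CH3CHO, −78 °C; NH4Cl (aq)
Reagents that add atoms: acetaldehyde, CC=O
Why: Aldol addition of the lactone lithium enolate; the enolate belongs to a cis-fused bicyclo[3.3.0] system and reacts on its convex face (that of H5 and the vinyl group), so C3 becomes cis to C1 and the C18 methyl is turned to the concave face, which fixes C4.

Step 15
Reactants: 19 4-(1-hydroxyethyl) lactone
Product: 20 4-acetyl lactone (C3 ketone, C2 methyl)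
Conditions: Dess–Martin periodinane, NaHCO3, CH2Cl2, rt
Reagents that add atoms: none
Why: Dess–Martin oxidation of the secondary alcohol; C4 is quaternary, so the β-keto lactone cannot epimerize.

Step 16
Reactants: 20 4-acetyl lactone
Product: 22 C1 aldehyde C3 methyl ketone, via vicinal diol 21 (not isolated)
Conditions: OsO4 (2 mol%), NaIO4 (4 equiv), 2,6-lutidine, dioxane/H2O, rt
Reagents that add atoms: osmium tetroxide, O=[Os](=O)(=O)=O; sodium periodate, [Na+].[O-]I(=O)(=O)=O; water, O
Why: Lemieux–Johnson cleavage: dihydroxylation of the only alkene (the silyl-capped alkyne is inert) and periodate cleavage give an aldehyde that has no α-hydrogen.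

Step 17
Reactants: 22 C1 aldehyde C3 methyl ketone
Product: 24 ring A 3-ketone 1β-triethylsilyl ether, via lithium aldolate 23 (not isolated)
Conditions: LiN(SiMe3)2 (1.1 equiv), THF, −78 °C; then Et3SiOTf, −78 °C
Reagents that add atoms: triethylsilyl trifluoromethanesulfonate, CC[Si](CC)(CC)OS(=O)(=O)C(F)(F)F
Why: Intramolecular aldol addition (6-enolexo-exo-trig) closing ring A: only the C2 methyl can be enolized and only the C1 aldehyde can accept; in the chair Zimmerman–Traxler transition state lithium bridges O3 and O1 and the C1=O bond lies antiperiplanar to the C10–O bond (Cornforth arrangement), which puts O1 axial on the face away from the lactone (1β), and silylation at −78 °C blocks retro-aldol and elimination.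

Step 18
Reactants: 24 ring A 3-ketone 1β-triethylsilyl ether
Product: 25 3β-alcohol 1β-triethylsilyl ether
Conditions: LiBH(s-Bu)3, THF, −78 °C; AcOH quench at −78 °C
Reagents that add atoms: none
Why: Ketone reduction with a bulky borohydride: axial delivery from the β-face is blocked by the 1,3-diaxial 1β-silyloxy group and H5, so hydride enters from the α-face and gives the axial 3β-alcohol; low temperature and the acidic quench avoid retro-aldol of the β-hydroxy lactone.

Step 19
Reactants: 25 3β-alcohol 1β-triethylsilyl ether
Product: 27 1β,3β,7-triol 13-ketone, via desilylated ketal 26 (not isolated)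
Conditions: Bu4NF, AcOH, THF, rt → 40 °C; then 2 M HCl, rt
Reagents that add atoms: water, O
Why: Buffered fluoride desilylation removes both silyl ethers and the alkynylsilane without generating a free C3 alkoxide; acid hydrolysis of the dioxolane in the same flask frees the C13 ketone.

Step 20
Reactants: 27 1β,3β,7-triol 13-ketone
Product: 28 GA55 7-alcohol (1β,3β,7,13-tetraol, ring D closed)
Conditions: SmI2 (4 equiv), HMPA, t-BuOH, THF, 0 °C → rt
Reagents that add atoms: none
Why: Ketyl–alkyne reductive cyclization: one-electron reduction of the only ketone, 5-exo-dig addition of the C13 ketyl to C16, and reduction and protonation of the vinyl radical give the tertiary alcohol and the exocyclic alkene; the C13 configuration is dictated by the bridging geometry, and the lactone and free hydroxyls are inert.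

Step 21
Reactants: 28 GA55 7-alcohol
Product: 30 GA55, via C7 aldehyde 29 (not isolated)
Conditions: TEMPO (20 mol%), PhI(OAc)2, CH2Cl2, rt; then NaClO2, NaH2PO4, 2-methylbut-2-ene, t-BuOH/H2O, 0 °C
Reagents that add atoms: sodium chlorite, [Na+].[O-]Cl=O
Why: Oxoammonium (TEMPO) oxidation is selective for the primary C7 alcohol over the hindered axial secondary and tertiary alcohols; Pinnick oxidation of the aldehyde under buffered, non-basic conditions leaves C6, the 3-hydroxy lactone and the 16-ene untouched.

## Compound list

1 | (S)-4-benzyloxazolidin-2-one | O=C1N[C@@H](Cc2ccccc2)CO1 | starting material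
2 | pent-4-enoyl chloride | C=CCCC(Cl)=O | starting material
3 | (S)-4-benzyl-3-(pent-4-enoyl)oxazolidin-2-one | C=CCCC(=O)N1[C@@H](Cc2ccccc2)COC1=O | intermediate
4 | (S)-4-benzyl-3-[(R)-2-(hydroxymethyl)pent-4-enoyl]oxazolidin-2-one | C=CC[C@H](CO)C(=O)N1[C@@H](Cc2ccccc2)COC1=O | intermediate
5 | (R)-2-(hydroxymethyl)-N-methoxy-N-methylpent-4-enamide | C=CC[C@H](CO)C(=O)N(C)OC | intermediate
6 | (R)-2-[(tert-butyldiphenylsilyloxy)methyl]-N-methoxy-N-methylpent-4-enamide | C=CC[C@H](CO[Si](c1ccccc1)(c1ccccc1)C(C)(C)C)C(=O)N(C)OC | intermediate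
7 | (R)-4-[(tert-butyldiphenylsilyloxy)methyl]hepta-1,6-dien-3-one | C=CC[C@H](CO[Si](c1ccccc1)(c1ccccc1)C(C)(C)C)C(=O)C=C | intermediate
8 | (R)-5-[(tert-butyldiphenylsilyloxy)methyl]cyclopent-2-en-1-one | O=C1C=CC[C@@H]1CO[Si](c1ccccc1)(c1ccccc1)C(C)(C)C | intermediate
9 | 3-bromo-1-(trimethylsilyl)prop-1-yne | C[Si](C)(C)C#CCBr | starting material
10 | (5R)-5-[(tert-butyldiphenylsilyloxy)methyl]-1-[3-(trimethylsilyl)prop-2-yn-1-yl]cyclopent-2-en-1-ol (C1 epimers) | C[Si](C)(C)C#CCC1(O)C=CC[C@@H]1CO[Si](c1ccccc1)(c1ccccc1)C(C)(C)C | intermediate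
11 | (S)-4-[(tert-butyldiphenylsilyloxy)methyl]-3-[3-(trimethylsilyl)prop-2-yn-1-yl]cyclopent-2-en-1-one | O=C1C=C(CC#C[Si](C)(C)C)[C@@H](CO[Si](c2ccccc2)(c2ccccc2)C(C)(C)C)C1 | intermediate
12 | but-3-en-2-one | CC(=O)C=C | starting material
13 | 2-(tert-butyldimethylsilyloxy)buta-1,3-diene | C=CC(=C)O[Si](C)(C)C(C)(C)C | intermediate
14 | cis-hydrindanone silyl enol ether (rings B and C; 10-ketone; 12-ene 13-silyloxy; 8β-silylpropargyl; 6β-silyloxymethyl; 9β-H) | C[Si](C)(C)C#CC[C@]23CC(O[Si](C)(C)C(C)(C)C)=CC[C@H]2C(=O)C[C@@H]3CO[Si](c4ccccc4)(c4ccccc4)C(C)(C)C | intermediate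
15 | 13,13-ethylenedioxy 10-ketone | C[Si](C)(C)C#CC[C@]23CC4(OCCO4)CC[C@H]2C(=O)C[C@@H]3CO[Si](c5ccccc5)(c5ccccc5)C(C)(C)C | intermediate
16 | 5α-(1-ethoxy-1-oxopropan-2-yl) 10-ketone (5β-H; C4 unassigned) | C[Si](C)(C)C#CC[C@]23CC4(OCCO4)CC[C@H]2C(=O)[C@@H](C(C)C(=O)OCC)[C@@H]3CO[Si](c5ccccc5)(c5ccccc5)C(C)(C)C | intermediate
17 | 10α-hydroxy-10β-vinyl ethyl ester (formed as its alkoxide) | C[Si](C)(C)C#CC[C@]23CC4(OCCO4)CC[C@H]2[C@](O)(C=C)[C@@H](C(C)C(=O)OCC)[C@@H]3CO[Si](c5ccccc5)(c5ccccc5)C(C)(C)C | intermediate
18 | 10β-vinyl 19,10-γ-lactone (4-methyl, C4 epimers) | C[Si](C)(C)C#CC[C@]23CC4(OCCO4)CC[C@H]2[C@@]1(C=C)OC(=O)C(C)[C@H]1[C@@H]3CO[Si](c5ccccc5)(c5ccccc5)C(C)(C)C | intermediate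
19 | 4-(1-hydroxyethyl) lactone (C3 on the face of H5 and vinyl; carbinol epimers) | C[Si](C)(C)C#CC[C@]23CC4(OCCO4)CC[C@H]2[C@@]1(C=C)OC(=O)[C@@](C)([C@H]1[C@@H]3CO[Si](c5ccccc5)(c5ccccc5)C(C)(C)C)C(C)O | intermediate
20 | 4-acetyl lactone | C[Si](C)(C)C#CC[C@]23CC4(OCCO4)CC[C@H]2[C@@]1(C=C)OC(=O)[C@@](C)([C@H]1[C@@H]3CO[Si](c5ccccc5)(c5ccccc5)C(C)(C)C)C(C)=O | intermediate
21 | vicinal diol from the vinyl group (carbinol epimers) | C[Si](C)(C)C#CC[C@]23CC4(OCCO4)CC[C@H]2[C@@]1(C(O)CO)OC(=O)[C@@](C)([C@H]1[C@@H]3CO[Si](c5ccccc5)(c5ccccc5)C(C)(C)C)C(C)=O | intermediate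
22 | C1 aldehyde C3 methyl ketone | C[Si](C)(C)C#CC[C@]23CC4(OCCO4)CC[C@H]2[C@@]1(C=O)OC(=O)[C@@](C)([C@H]1[C@@H]3CO[Si](c5ccccc5)(c5ccccc5)C(C)(C)C)C(C)=O | intermediate
23 | lithium 1β-aldolate of the ring A 3-ketone | C[Si](C)(C)C#CC[C@]23CC4(OCCO4)CC[C@H]2[C@@]12OC(=O)[C@@](C)([C@H]1[C@@H]3CO[Si](c5ccccc5)(c5ccccc5)C(C)(C)C)C(=O)C[C@H]2O[Li] | intermediate
24 | ring A 3-ketone 1β-triethylsilyl ether | C[Si](C)(C)C#CC[C@]23CC4(OCCO4)CC[C@H]2[C@@]12OC(=O)[C@@](C)([C@H]1[C@@H]3CO[Si](c5ccccc5)(c5ccccc5)C(C)(C)C)C(=O)C[C@H]2O[Si](CC)(CC)CC | intermediate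
25 | 3β-alcohol 1β-triethylsilyl ether | C[Si](C)(C)C#CC[C@]23CC4(OCCO4)CC[C@H]2[C@@]12OC(=O)[C@@](C)([C@H]1[C@@H]3CO[Si](c5ccccc5)(c5ccccc5)C(C)(C)C)[C@@H](O)C[C@H]2O[Si](CC)(CC)CC | intermediate
26 | 1β,3β,7-triol 13-ketal with terminal alkyne | C#CC[C@]23CC4(OCCO4)CC[C@H]2[C@@]12OC(=O)[C@@](C)([C@H]1[C@@H]3CO)[C@@H](O)C[C@H]2O | intermediate
27 | 1β,3β,7-triol 13-ketone (8β-propargyl) | C#CC[C@]23CC(=O)CC[C@H]2[C@@]12OC(=O)[C@@](C)([C@H]1[C@@H]3CO)[C@@H](O)C[C@H]2O | intermediate
28 | GA55 7-alcohol | C=C1C[C@]23C[C@@]1(O)CC[C@H]2[C@@]12OC(=O)[C@@](C)([C@H]1[C@@H]3CO)[C@@H](O)C[C@H]2O | intermediate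
29 | GA55 7-aldehyde | C=C1C[C@]23C[C@@]1(O)CC[C@H]2[C@@]12OC(=O)[C@@](C)([C@H]1[C@@H]3C=O)[C@@H](O)C[C@H]2O | intermediate
30 | GA55 | C=C1C[C@]23C[C@@]1(O)CC[C@H]2[C@@]12OC(=O)[C@@](C)([C@H]1[C@@H]3C(=O)O)[C@@H](O)C[C@H]2O | target

## Step count and least certain steps

Total: 21 steps. Longest linear sequence: 20 steps (steps 1–8 and 10–21; step 9 is a one-step branch).

Step 10 (key step). The most likely failure is slow cycloaddition of the β,β-disubstituted enone, so that the diene is consumed by the Lewis acid first; facial selectivity could also erode if the promoter chelates the C7 oxygen. Fallback: from 11, cycloaddition with the far more nucleophilic (E)-1-methoxy-3-(trimethylsilyloxy)buta-1,3-diene should give the 11-methoxy silyl enol ether adduct F1. Trifluoroacetic acid then removes methanol and the silyl group to give the 11-en-13-one F2, and conjugate reduction with [(Ph3P)CuH]6 gives the 10,13-dione F3. Selective dioxolane formation at the unhindered cyclohexanone (Me3SiOCH2CH2OSiMe3, Me3SiOTf cat., CH2Cl2, −78 °C) returns to 15.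

Step 12. Displacement at a secondary triflate may lose to elimination (giving an acrylate and then a Michael adduct) or to O-alkylation, and facial control at C5 may be incomplete. Fallback: from 15, alkylation of the same enolate with ethyl bromoacetate gives the 5α-(ethoxycarbonylmethyl) ketone F4. Organocerium vinyl addition and lactonization give the C4-unsubstituted vinyl lactone F5, and methylation of its lithium enolate (LiN(iPr)2, MeI) returns to 18.

Step 13. The C10 ketone is flanked by two branched carbons, so addition may be slow and enolization or attack at the ester may compete. Fallback: from 16, the smaller ethynyl nucleophile (HC≡CMgBr, CeCl3) gives, after lactonization, the 10β-ethynyl lactone F6. Semi-hydrogenation over Pd/CaCO3 poisoned with Pb(OAc)2 and quinoline, which spares the hindered silyl-capped alkyne, returns to 18.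

Step 17. The amide base may add to the aldehyde, the aldolate may eliminate or revert on warming, and the C1 oxygen may end equatorial if the chelated transition state is not followed. Fallback: from 22, amine-catalysed aldol condensation (piperidinium acetate, benzene, 60 °C) gives the ring A 1-en-3-one F7. Nucleophilic epoxidation (t-BuOOH, DBU) anti to the C10–O bond gives the 1β,2β-epoxy ketone F8, and reductive opening with SmI2 (THF/MeOH, −78 °C) gives the free 1β-hydroxy 3-ketone F9. Silylation (Et3SiOTf, 2,6-lutidine) returns to 24.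

Step 20. The ketyl may be reduced to the secondary alcohol or dimerize before it cyclizes, and the trivalent samarium alkoxides may trigger retro-aldol of the 3-hydroxy lactone. Fallback: from 27, Markovnikov bromoboration–protonolysis of the terminal alkyne (B-bromo-9-borabicyclo[3.3.1]nonane in excess, then AcOH) gives the 2-bromoallyl ketone F10. Intramolecular Nozaki–Hiyama–Kishi addition (CrCl2, NiCl2 cat., DMSO) returns to 28.

## Further compounds

F1 | step 10 | 11-methoxy 13-(trimethylsilyloxy)-12-ene adduct (C11 epimers) | C[Si](C)(C)C#CC[C@]23CC(O[Si](C)(C)C)=CC(OC)[C@H]2C(=O)C[C@@H]3CO[Si](c4ccccc4)(c4ccccc4)C(C)(C)C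
F2 | step 10 | 11-en-13-one 10-ketone | C[Si](C)(C)C#CC[C@]23CC(=O)C=C[C@H]2C(=O)C[C@@H]3CO[Si](c4ccccc4)(c4ccccc4)C(C)(C)C
F3 | step 10 | 10,13-dione | C[Si](C)(C)C#CC[C@]23CC(=O)CC[C@H]2C(=O)C[C@@H]3CO[Si](c4ccccc4)(c4ccccc4)C(C)(C)C
F4 | step 12 | 5α-(2-ethoxy-2-oxoethyl) 10-ketone | C[Si](C)(C)C#CC[C@]23CC4(OCCO4)CC[C@H]2C(=O)[C@@H](CC(=O)OCC)[C@@H]3CO[Si](c5ccccc5)(c5ccccc5)C(C)(C)C
F5 | step 12 | 10β-vinyl 19,10-γ-lactone without the C4 methyl | C[Si](C)(C)C#CC[C@]23CC4(OCCO4)CC[C@H]2[C@@]1(C=C)OC(=O)C[C@H]1[C@@H]3CO[Si](c5ccccc5)(c5ccccc5)C(C)(C)C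
F6 | step 13 | 10β-ethynyl 19,10-γ-lactone (C4 epimers) | C[Si](C)(C)C#CC[C@]23CC4(OCCO4)CC[C@H]2[C@@]1(C#C)OC(=O)C(C)[C@H]1[C@@H]3CO[Si](c5ccccc5)(c5ccccc5)C(C)(C)C
F7 | step 17 | ring A 1-en-3-one | C[Si](C)(C)C#CC[C@]23CC4(OCCO4)CC[C@H]2[C@@]12OC(=O)[C@@](C)([C@H]1[C@@H]3CO[Si](c5ccccc5)(c5ccccc5)C(C)(C)C)C(=O)C=C2
F8 | step 17 | 1β,2β-epoxy 3-ketone | C[Si](C)(C)C#CC[C@]23CC4(OCCO4)CC[C@H]2[C@@]12OC(=O)[C@@](C)([C@H]1[C@@H]3CO[Si](c5ccccc5)(c5ccccc5)C(C)(C)C)C(=O)[C@H]6O[C@H]62
F9 | step 17 | 1β-hydroxy 3-ketone (free alcohol) | C[Si](C)(C)C#CC[C@]23CC4(OCCO4)CC[C@H]2[C@@]12OC(=O)[C@@](C)([C@H]1[C@@H]3CO[Si](c5ccccc5)(c5ccccc5)C(C)(C)C)C(=O)C[C@H]2O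
F10 | step 20 | 8β-(2-bromoallyl) 1β,3β,7-triol 13-ketone | C=C(Br)C[C@]23CC(=O)CC[C@H]2[C@@]12OC(=O)[C@@](C)([C@H]1[C@@H]3CO)[C@@H](O)C[C@H]2O
A1 | alternative 1 | GA55 1,3-bis(tert-butyldimethylsilyl) ether | C=C1C[C@]23C[C@@]1(O)CC[C@H]2[C@@]12OC(=O)[C@@](C)([C@H]1[C@@H]3C(=O)O)[C@@H](O[Si](C)(C)C(C)(C)C)C[C@H]2O[Si](C)(C)C(C)(C)C
A2 | alternative 1 | steviol | C=C1C[C@]23C[C@@]1(O)CC[C@H]2[C@]1(C)CCC[C@@](C)(C(=O)O)[C@H]1CC3
A3 | alternative 1 | 6-diazo-7-ketone with six-membered ring B (19,10-lactone, 1,3-bis-silyl ether) | C=C1C[C@]23C[C@@]1(O)CC[C@H]2[C@@]12OC(=O)[C@@](C)([C@H]1C(=[N+]=[N-])C3=O)[C@@H](O[Si](C)(C)C(C)(C)C)C[C@H]2O[Si](C)(C)C(C)(C)C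
A4 | alternative 2 | B/C/D tricycle (10-ketone, 9(11)-ene, C16 silyl enol ether, 13-silyloxy, C6 gem-diester) | C[Si](C)(C)OC1=C[C@]23C[C@@]1(O[Si](C)(C)C(C)(C)C)CC=C2C(=O)CC3(C(=O)OC)C(=O)OC
A5 | alternative 2 | vinyl diazoketone tethered to a 1,2-bis(silyloxy)cyclopentadiene | C=CC(=[N+]=[N-])C(=O)CC(C(=O)OC)(C(=O)OC)C1=CC(O[Si](C)(C)C)=C(O[Si](C)(C)C(C)(C)C)C1
A6 | alternative 3 | 3β-hydroxy 19,10-ether (1-deoxy, C7 nitrile, 16-ketone, 13-silyloxy) | O=C1C[C@]23C[C@@]1(O[Si](C)(C)C(C)(C)C)CC[C@H]2[C@@]12OC[C@@](C)([C@H]1[C@@H]3C#N)[C@@H](O)CC2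
A7 | alternative 3 | (3S,4S)-epoxy alcohol with the C5=C10 alkene | O=C1C[C@]23C[C@@]1(O[Si](C)(C)C(C)(C)C)CC[C@H]2C(CC[C@@H]4O[C@@]4(C)CO)=C[C@@H]3C#N
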